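The numbers in the tables were computed for substances that don't exist.

Watch the solid. Two earlier runs stand behind three new flasks, and the question is about the target at the end.

| flask | solid substrate | remark | time |
|---|---|---|---|
| south-west | 0.75 M | run made earlier |  |
| north-west | 1.7 M | run made earlier |  |
| autumn | 0.80 M |  | 5.0 d |
| spring | 1.5 M |  | 5.0 d |
| summer | 3.0 M |  | 5.0 d |

| run | time / d | target / % | solid substrate / % |
|---|---|---|---|
| south-west | 0.625 | 14 | 25 |
| south-west | 1.25 | 35 | 0 |
| south-west | 2.00 | 45 | 3 |
| south-west | 3.00 | 49 | 0 |
| south-west | 4.00 | 49 | 0 |
| north-west | 0.333 | 1 | 76 |
| north-west | 0.833 | 11 | 60 |
| north-west | 1.67 | 29 | 25 |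
| north-west | 2.50 | 38 | 2 |
| north-west | 4.00 | 36 | 0 |

(scatter of a reading: 2 percentage points)

- percent here means solid substrate units held: one target counts as two
- solid substrate is a solid; its amount is given per volume of the solution
- what was read earlier has a scatter of 2 percentage points, one standard deviation
- at the start none of the solid substrate is in solution
- "hardly changes" means that all values lie within two and a half points (for a concentration: within two and a half percent of the largest)

- [target] at the end for autumn, spring, summer, in this order
- the shape of the row from first to last (falls, then rises / rises all the way / rises, then falls / hardly changes / falls all the way)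

Take the north-west run and follow one rate: how fast the fraction of the charge still solid falls. At the start you read a fall to 76 % in 0.333 d, which is 0.721 /d. From there to 1.67 d, where 25 % is left, the reading is 0.381 /d, about half the opening rate.

I take this slowing to be the solution filling up, though that is my picture and the readings don't prove it. I also assume that the amount dissolving per day doesn't depend on how much solid lies there, which makes this a zero-order stretch. A steady rate integrates to a straight line: the fraction left is one minus time over T.

T is the clearing time 2.62 d, the time the slowed rate needs to take the north-west charge to zero, and I let it grow in step with the charge, which assumes the same amount dissolving per day in each flask. That gives 1.23 d for autumn, 2.31 d for spring and 4.63 d for summer. At the opening rate summer would need 2.45 d, so the slowing costs it about twice the time. Even so, the reckoned time for summer, the longest of the three, ends before 5.0 d. My reckoning therefore has each charge dissolved by the end, and I leave the row itself to the forecast.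

The forecast gives 0.195 M, 0.29 M and 0.43 M, a row that rises all the way. It expects the solid to last “about 1.2 d at 0.80 M, 2.2 d at 1.5 M and 4.3 d at 3.0 M, so all three runs finish dissolving within 5 d”.

The flask gives 0.178 M, 0.293 M and 0.468 M, a row that rises all the way.

    2 starting material → target (k = 8.90 × 10⁻⁶ /M/s)
    starting material + target → side product (k = 8.50 × 10⁻⁶ /M/s)
    solid substrate ⇌ starting material, rate k3*(cs3 - [starting material]) while solid is left; crystals form when [starting material] > cs3 (solubility = 1.10 M, k = 1.30 × 10⁻⁵ /s)
    starting material → decomposition product (k = 4.80 × 10⁻⁸ /s)

The forecast held. Its summer clearing time and mine differ, yet both lie before the end, and summer stands at 0 % solid at 5.00 d. At 2.50 d the clearing time predicts 46.0 % left in summer, and the flask holds 42.8 %. For spring it gives 2.31 d, and at 2.50 d spring holds 0 % solid.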